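**Retrosynthetic overview**

1. Endgame: the cyclic enol ether 16 (C7=C8–OMe, racemic at C5) is hydrogenated with a chiral iridium catalyst. This sets C8 and keeps only the matched (5S)-enantiomer (kinetic resolution), giving the cis-(5S,8R) target 17.
2. Key disconnection: ring B (the carbocycle) is cut at C8–C8a and at C5–C6. This gives bromopyridinone 10 (ring A with the nonyl group on C4a and bromine on C8a) and methoxyallene 11 (C6–C7–C8, already carrying the C8 methoxy group).
3. Enabling feature: in ring A the CH2 of the nonyl group (C5) and C8a are ortho across the C4a=C8a bond, which has enaminone (alkene-like) character. An allene on C8a is therefore a vinylallene whose central carbon C7 lies 1,5 to a C5–H. Cross-coupling (C8–C8a) can then be followed in the same flask by a [1,5]-hydrogen shift and a 6π-electrocyclization (C5–C6) that restores the aromatic pyridinone.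
4. Order of rings: ring A comes first, from maltol (pyranone, then N-hydroxypyridinone, then N-methoxypyridinone), followed by iodine at C4a, bromine at C8a and a site-selective Negishi coupling for the nonyl group. Ring B is formed second, in the key step.

Key step: step 7

Remark: atoms are named with the quinolinone numbering of the target throughout (N1, C2, C3, C4, C4a, C5 to C8, C8a). Ring carbons 5 and 6 in the names of the monocyclic pyridinones are the later C4a and C8a, and the CH2 of the nonyl group is the later C5.

**Route**

Step 1
Reactants: 1 maltol (3-hydroxy-2-methyl-4H-pyran-4-one)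
Product: 2 3-methoxy-2-methyl-4H-pyran-4-one
Conditions: MeI, K2CO3, acetone, reflux
Reagents that add atoms: iodomethane, CI
Why: Williamson O-methylation of the acidic enolic 3-hydroxyl group should be clean because no other nucleophilic site is present.

Step 2
Reactants: 2 3-methoxy-2-methyl-4H-pyran-4-one
Product: 3 1-hydroxy-3-methoxy-2-methylpyridin-4(1H)-one
Conditions: NH2OH·HCl, NaOAc, EtOH–H2O, reflux
Reagents that add atoms: hydroxylamine hydrochloride, Cl.NO
Why: Pyranone-to-pyridinone exchange (conjugate addition of the hydroxylamine nitrogen next to the ring oxygen, ring opening and re-closure with loss of water, an ANRORC-type sequence) should turn the 4-pyranone into the N-hydroxy-4-pyridinone.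

Step 3
Reactants: 3 1-hydroxy-3-methoxy-2-methylpyridin-4(1H)-one
Product: 4 1,3-dimethoxy-2-methylpyridin-4(1H)-one
Conditions: MeI, K2CO3, DMF, 25 °C
Reagents that add atoms: iodomethane, CI
Why: O-Alkylation of the N-hydroxypyridinone (a cyclic vinylogous hydroxamic acid) should occur on the N–O oxygen, its most nucleophilic site, and give the N-methoxy group of the target.

Step 4
Reactants: 4 1,3-dimethoxy-2-methylpyridin-4(1H)-one
Product: 5 5-iodo-1,3-dimethoxy-2-methylpyridin-4(1H)-one
Conditions: NIS, MeCN, 25 °C
Reagents that add atoms: N-iodosuccinimide, O=C1CCC(=O)N1I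
Why: Electrophilic iodination of an enaminone should go to the α-carbon of the N–C=C–C=O unit (the later C4a), the only nucleophilic ring position left.

Step 5
Reactants: 5 5-iodo-1,3-dimethoxy-2-methylpyridin-4(1H)-one
Product: 7 6-bromo-5-iodo-1,3-dimethoxy-2-methylpyridin-4(1H)-one, via chloromagnesio pyridinone 6 (not isolated)
Conditions: TMPMgCl·LiCl, THF, −60 °C; then BrCl2C–CCl2Br, −60 to 0 °C
Reagents that add atoms: 1,2-dibromo-1,1,2,2-tetrachloroethane, BrC(Cl)(Cl)C(Cl)(Cl)Br
Why: Directed deprotonative magnesiation with a hindered magnesium amide should take place at the only ring C–H (the later C8a), which is acidified by the neighbouring iodine and the N-methoxy group, and the aryl magnesium species is then brominated by the electrophilic bromine source.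

Step 6
Reactants: 7 6-bromo-5-iodo-1,3-dimethoxy-2-methylpyridin-4(1H)-one; 8 nonylmagnesium bromide
Product: 10 6-bromo-1,3-dimethoxy-2-methyl-5-nonylpyridin-4(1H)-one, via nonylzinc chloride 9 (not isolated)
Conditions: 8, ZnCl2, THF, 0 °C; then 7, Pd(dppf)Cl2 (cat.), THF, 25 °C
Reagents that add atoms: none
Why: Negishi cross-coupling in which zerovalent palladium inserts faster into the C–I bond than into the C–Br bond and the dppf ligand suppresses β-hydride elimination, so the nonyl chain (C5 plus the octyl group of the target) should be attached at the later C4a only.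

Step 7
Reactants: 10 6-bromo-1,3-dimethoxy-2-methyl-5-nonylpyridin-4(1H)-one; 11 methoxyallene
Product: 16 rac-1,3,8-trimethoxy-2-methyl-5-octyl-5,6-dihydroquinolin-4(1H)-one, via lithiated methoxyallene 12 (not isolated), via methoxyallenylzinc chloride 13 (not isolated), via aryl allenyl ether 14 (not isolated), via ortho-quinodimethane 15 (not isolated)
Conditions: 11, n-BuLi, THF, −40 °C; ZnCl2, −40 to 0 °C; then 10, Pd(OAc)2 (cat.), SPhos (cat.), THF, 25 °C; then toluene, 90 °C; NaHCO3 work-up, Et3N-deactivated silica
Reagents that add atoms: none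
Why: Proposed new method: zerovalent palladium inserts into the C–Br bond of 10 and couples it with the allenylzinc reagent 13 (Negishi coupling, forms C8–C8a), which puts the central allene carbon C7 of 14 in a 1,5-relationship to the C5–H2 of the nonyl group across the enaminone-like C4a=C8a bond, so that 14 is in effect a vinylallene. On heating, a suprafacial [1,5]-hydrogen shift from C5 to C7 should give the ortho-quinodimethane 15, whose triene C5=C4a–C8a=C8–C7=C6 should close by a thermal disrotatory 6π-electrocyclization that forms C5–C6 and restores the aromatic pyridinone, which is the driving force. The closest known reactions are palladium-catalysed couplings of alkoxyallenyl metals with aryl halides, the [1,5]-hydrogen shift of vinylallenes, and the tandem [1,5]-hydrogen shift/6π-electrocyclization of ortho-substituted aryl allenes and ketenimines to dihydronaphthalenes and quinolines; the sequence has not been run as one operation on an alkylpyridinone. Ring B is closed in the electrocyclization (all six ring atoms lie in the cyclic transition state, a 6-endo mode). C5 is formed in this closure with no chiral element present and is therefore racemic in 16, while C8 is still sp2; both centres are dealt with in step 8. The selectivities needed are coupling at the allenyl and not the propargyl terminus, which the α-methoxy zinc reagent should secure, and a geometry of 15 with the octyl chain pointing toward C4 and away from C8, which follows from the less crowded transition state of the hydrogen shift and keeps the chain C–H bonds from a second [1,5]-shift, while the hydrogen shift itself places the vinyl group cis to C4a as the ring closure requires.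

Step 8
Reactants: 16 rac-1,3,8-trimethoxy-2-methyl-5-octyl-5,6-dihydroquinolin-4(1H)-one
Product: 17 (5S,8R)-1,3,8-trimethoxy-2-methyl-5-octyl-5,6,7,8-tetrahydroquinolin-4(1H)-one (Waltherione K)
Conditions: H2 (50 bar), [Ir(cod)(tBu-PHOX)]BArF (cat., ligand antipode that gives 8R), CH2Cl2, 25 °C; stopped when the matched enantiomer is consumed; chromatography
Reagents that add atoms: none
Why: Iridium-catalysed asymmetric hydrogenation of a trisubstituted enol ether: the catalyst sets C8 as R, and because only in (5S)-16 the catalyst-preferred face is also the face opposite the pseudoaxial octyl group, this enantiomer should react fast to the cis product 17, while the mismatched (5R)-enantiomer reacts slowly and is removed as recovered 16 or as the trans diastereomer, so the step sets C8 and selects C5 (kinetic resolution).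

**Compound list**

1 | maltol (3-hydroxy-2-methyl-4H-pyran-4-one) | Cc1occc(=O)c1O | starting material
2 | 3-methoxy-2-methyl-4H-pyran-4-one | COc1c(C)occc1=O | intermediate
3 | 1-hydroxy-3-methoxy-2-methylpyridin-4(1H)-one | COc1c(C)n(O)ccc1=O | intermediate
4 | 1,3-dimethoxy-2-methylpyridin-4(1H)-one | COc1c(C)n(OC)ccc1=O | intermediate
5 | 5-iodo-1,3-dimethoxy-2-methylpyridin-4(1H)-one | COc1c(C)n(OC)cc(I)c1=O | intermediate
6 | 6-(chloromagnesio)-5-iodo-1,3-dimethoxy-2-methylpyridin-4(1H)-one | COc1c(C)n(OC)c([Mg]Cl)c(I)c1=O | intermediate
7 | 6-bromo-5-iodo-1,3-dimethoxy-2-methylpyridin-4(1H)-one | COc1c(C)n(OC)c(Br)c(I)c1=O | intermediate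
8 | nonylmagnesium bromide | CCCCCCCCC[Mg]Br | starting material
9 | nonylzinc chloride | CCCCCCCCC[Zn]Cl | intermediate
10 | 6-bromo-1,3-dimethoxy-2-methyl-5-nonylpyridin-4(1H)-one | CCCCCCCCCc1c(Br)n(OC)c(C)c(OC)c1=O | intermediate
11 | methoxyallene (1-methoxypropa-1,2-diene) | COC=C=C | starting material
12 | (1-methoxypropa-1,2-dien-1-yl)lithium | [Li]C(OC)=C=C | intermediate
13 | (1-methoxypropa-1,2-dien-1-yl)zinc chloride | Cl[Zn]C(OC)=C=C | intermediate
14 | 1,3-dimethoxy-6-(1-methoxypropa-1,2-dien-1-yl)-2-methyl-5-nonylpyridin-4(1H)-one | CCCCCCCCCc1c(C(OC)=C=C)n(OC)c(C)c(OC)c1=O | intermediate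
15 | (5Z,6Z)-1,3-dimethoxy-6-(1-methoxyprop-2-en-1-ylidene)-2-methyl-5-nonylidene-5,6-dihydropyridin-4(1H)-one | CCCCCCCC/C=C1/C(=C(/OC)C=C)N(OC)C(C)=C(OC)C1=O | intermediate
16 | rac-1,3,8-trimethoxy-2-methyl-5-octyl-5,6-dihydroquinolin-4(1H)-one (racemic at C5) | CCCCCCCCC1CC=C(OC)c2c1c(=O)c(OC)c(C)n2OC | intermediate
17 | (5S,8R)-1,3,8-trimethoxy-2-methyl-5-octyl-5,6,7,8-tetrahydroquinolin-4(1H)-one (Waltherione K) | CCCCCCCC[C@H]1CC[C@@H](OC)c2c1c(=O)c(OC)c(C)n2OC | target

**Step count and risks**

Total step count: 8. Longest linear sequence: 8 steps (from maltol).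

Steps most likely to fail:

1. Step 7 (proposed new method). The thermal stage may stall, because the [1,5]-hydrogen shift has to break the cyclic conjugation of ring A; the aryl allenyl ether 14 could then oligomerize or be hydrolysed before ring closure. Coupling through the propargyl terminus would also divert material. The fallback uses known reactions only, builds ring B by ring-closing metathesis, sets out from 7 and comes back at 17.
   - Suzuki–Miyaura coupling of 7 at the C–I bond with 2-(dec-1-en-2-yl)-4,4,5,5-tetramethyl-1,3,2-dioxaborolane (Pd(dppf)Cl2, K3PO4) would give 6-bromo-5-(dec-1-en-2-yl)-1,3-dimethoxy-2-methylpyridin-4(1H)-one F1.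
   - Bromine–magnesium exchange (iPrMgCl·LiCl, −40 °C) and DMF would give 3-(dec-1-en-2-yl)-1,5-dimethoxy-6-methyl-4-oxo-1,4-dihydropyridine-2-carbaldehyde F2.
   - Brown allylation with B-allyldiisopinocampheylborane (antipode chosen for the R carbinol) would give 5-(dec-1-en-2-yl)-6-[(1R)-1-hydroxybut-3-en-1-yl]-1,3-dimethoxy-2-methylpyridin-4(1H)-one F3.
   - NaH and MeI would give 5-(dec-1-en-2-yl)-1,3-dimethoxy-6-[(1R)-1-methoxybut-3-en-1-yl]-2-methylpyridin-4(1H)-one F4.
   - Ring-closing metathesis with the second-generation Grubbs catalyst would close ring B to (8R)-1,3,8-trimethoxy-2-methyl-5-octyl-7,8-dihydroquinolin-4(1H)-one F5.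
   - Hydrogenation (H2, Pd/C) from the face opposite the pseudoaxial C8 methoxy group would give 17.

2. Step 8. Catalyst control may be incomplete, or the enol ether may isomerize or hydrolyse under the acidic cationic iridium conditions. Either would erode enantiomeric purity, because the mismatched enantiomer then leaks into the mirror image of 17. The fallback sets out from 16 and comes back at 17.
   - Hydrolysis of the enol ether (1 M HCl, THF) would give rac-1,3-dimethoxy-2-methyl-5-octyl-6,7-dihydroquinoline-4,8(1H,5H)-dione F6.
   - Noyori asymmetric transfer hydrogenation (RuCl(p-cymene)(TsDPEN), antipode chosen for 8R, HCO2H/Et3N) should reduce both enantiomers under catalyst control. The cis alcohol (5S,8R)-8-hydroxy-1,3-dimethoxy-2-methyl-5-octyl-5,6,7,8-tetrahydroquinolin-4(1H)-one F7 is separated from its trans (5R,8R) diastereomer by chromatography.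
   - O-Methylation (NaH, MeI, THF) would give 17.

3. Step 5. Lateral deprotonation of the C2 methyl group may compete with ring magnesiation, and the ortho-iodo magnesium species 6 may lose magnesium halide to a hetaryne. The fallback sets out from 4 and comes back at 7.
   - Bromination (NBS, MeCN) would give 5-bromo-1,3-dimethoxy-2-methylpyridin-4(1H)-one F8.
   - Treatment with LiN(iPr)2 (THF, −78 °C) should trigger a halogen dance, in which bromine moves to the later C8a and lithium settles between the carbonyl group and the bromine; quenching with I2 would give 7.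

**Further compounds**

F1 | step 7 | 6-bromo-5-(dec-1-en-2-yl)-1,3-dimethoxy-2-methylpyridin-4(1H)-one | C=C(CCCCCCCC)c1c(Br)n(OC)c(C)c(OC)c1=O
F2 | step 7 | 3-(dec-1-en-2-yl)-1,5-dimethoxy-6-methyl-4-oxo-1,4-dihydropyridine-2-carbaldehyde | C=C(CCCCCCCC)c1c(C=O)n(OC)c(C)c(OC)c1=O
F3 | step 7 | 5-(dec-1-en-2-yl)-6-[(1R)-1-hydroxybut-3-en-1-yl]-1,3-dimethoxy-2-methylpyridin-4(1H)-one | C=CC[C@@H](O)c1n(OC)c(C)c(OC)c(=O)c1C(=C)CCCCCCCC
F4 | step 7 | 5-(dec-1-en-2-yl)-1,3-dimethoxy-6-[(1R)-1-methoxybut-3-en-1-yl]-2-methylpyridin-4(1H)-one | C=CC[C@@H](OC)c1n(OC)c(C)c(OC)c(=O)c1C(=C)CCCCCCCC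
F5 | step 7 | (8R)-1,3,8-trimethoxy-2-methyl-5-octyl-7,8-dihydroquinolin-4(1H)-one | CCCCCCCCC1=CC[C@@H](OC)c2c1c(=O)c(OC)c(C)n2OC
F6 | step 8 | rac-1,3-dimethoxy-2-methyl-5-octyl-6,7-dihydroquinoline-4,8(1H,5H)-dione | CCCCCCCCC1CCC(=O)c2c1c(=O)c(OC)c(C)n2OC
F7 | step 8 | (5S,8R)-8-hydroxy-1,3-dimethoxy-2-methyl-5-octyl-5,6,7,8-tetrahydroquinolin-4(1H)-one | CCCCCCCC[C@H]1CC[C@@H](O)c2c1c(=O)c(OC)c(C)n2OC
F8 | step 5 | 5-bromo-1,3-dimethoxy-2-methylpyridin-4(1H)-one | COc1c(C)n(OC)cc(Br)c1=O
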